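**Retrosynthetic overview**
1. Target 21 ← global desilylation and alkene hydrogenation of the C4=C5 olefin 19, formed by cross-metathesis of two fragments of similar size.
2. Fragment A (homoallylic acetate 11) ← copper-catalysed opening of (R)-2-allyloxirane 4 by the aryl Grignard 9; 4 ← (R)-epichlorohydrin + vinylmagnesium bromide.
3. Aryl bromide 8 ← resorcinol by bis-silylation, iridium-catalysed C5–H borylation and bromodeboronation.
4. Fragment B (α-silyloxy ketone 18) ← Weinreb amide 15 + pentylmagnesium bromide; 15 ← methyl (R)-glycidate + vinylmagnesium bromide.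
5. Rings: the benzene ring is bought with resorcinol and no ring of the target is built; the oxirane of 4 is only a relay ring (closed in step 2, opened in step 6).

Assumption: both R-configured epoxides (1, 12) and THF solutions of the Grignard reagents 2 and 16 are bought; the metathesis alkene 19 is drawn as E, but the E/Z mixture is carried on because step 13 saturates it.

**Step 1**
Reactants: 1 (R)-epichlorohydrin [(2R)-2-(chloromethyl)oxirane]; 2 vinylmagnesium bromide
Product: 3 (2R)-1-chloropent-4-en-2-ol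
Conditions: 2 (1.1 equiv), CuI (10 mol%), THF, −78 → −30 °C; aqueous work-up
Reagents that add atoms: none
Why: Copper-catalysed Grignard opening of the epoxide at its unsubstituted carbon (SN2); the stereocentre of 1 is not touched, so R is carried over.

**Step 2**
Reactants: 3 (2R)-1-chloropent-4-en-2-ol
Product: 4 (2R)-2-(prop-2-en-1-yl)oxirane
Conditions: powdered NaOH, Et2O, rt; distil
Reagents that add atoms: none
Why: Intramolecular Williamson etherification in which the alkoxide displaces the primary chloride; the carbinol C–O bond is not broken, so the centre stays R.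

**Step 3**
Reactants: 5 resorcinol (benzene-1,3-diol)
Product: 6 1,3-bis[(triisopropylsilyl)oxy]benzene
Conditions: TIPSCl (2.3 equiv), imidazole (5 equiv), DMF, rt → 40 °C
Reagents that add atoms: triisopropylsilyl chloride (TIPSCl), CC(C)[Si](Cl)(C(C)C)C(C)C
Why: Imidazole-promoted O-silylation of both phenols gives bulky, Grignard-stable ethers that also block the ortho positions in the next step.

**Step 4**
Reactants: 6 1,3-bis[(triisopropylsilyl)oxy]benzene
Product: 7 2-{3,5-bis[(triisopropylsilyl)oxy]phenyl}-4,4,5,5-tetramethyl-1,3,2-dioxaborolane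
Conditions: [Ir(OMe)(cod)]2 (1.5 mol%), 4,4'-di-tert-butyl-2,2'-bipyridine (3 mol%), B2pin2 (1.0 equiv), THF, 80 °C
Reagents that add atoms: bis(pinacolato)diboron (B2pin2), CC1(C)OB(OC1(C)C)B1OC(C)(C)C(C)(C)O1
Why: Sterically controlled iridium-catalysed aromatic C–H borylation, where C5–H is the only C–H with no ortho substituent.

**Step 5**
Reactants: 7 2-{3,5-bis[(triisopropylsilyl)oxy]phenyl}-4,4,5,5-tetramethyl-1,3,2-dioxaborolane
Product: 8 1-bromo-3,5-bis[(triisopropylsilyl)oxy]benzene
Conditions: CuBr2 (3 equiv), MeOH/THF/H2O, 80 °C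
Reagents that add atoms: copper dibromide (CuBr2), Br[Cu]Br
Why: Copper-mediated ipso-bromodeboronation (boron-to-copper transmetallation, then C–Br bond formation) places bromine exactly where boron sat.

**Step 6**
Reactants: 8 1-bromo-3,5-bis[(triisopropylsilyl)oxy]benzene; 4 (2R)-2-(prop-2-en-1-yl)oxirane
Product: 10 (2R)-1-{3,5-bis[(triisopropylsilyl)oxy]phenyl}pent-4-en-2-ol, via arylmagnesium bromide 9 (not isolated)
Conditions: Mg turnings, I2 (cat.), THF, 60 °C; then CuI (10 mol%), 4 (1.2 equiv), −30 → 0 °C; aqueous work-up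
Reagents that add atoms: magnesium, [Mg] (held only in 9)
Why: Grignard formation followed by copper-catalysed SN2 opening of the epoxide at its CH2; the oxygen-bearing carbon is untouched, so (R)-4 gives the (R)-alcohol.

**Step 7**
Reactants: 10 (2R)-1-{3,5-bis[(triisopropylsilyl)oxy]phenyl}pent-4-en-2-ol
Product: 11 (2R)-1-{3,5-bis[(triisopropylsilyl)oxy]phenyl}pent-4-en-2-yl acetate
Conditions: Ac2O, pyridine, DMAP (cat.), CH2Cl2, rt
Reagents that add atoms: acetic anhydride, CC(=O)OC(C)=O
Why: DMAP-catalysed O-acylation of the only free hydroxyl, with retention at C2.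

**Step 8**
Reactants: 12 methyl (2R)-oxirane-2-carboxylate [methyl (R)-glycidate]; 2 vinylmagnesium bromide
Product: 13 methyl (2R)-2-hydroxypent-4-enoate
Conditions: 2 (1.3 equiv), CuBr·SMe2 (10 mol%), THF, −78 → −50 °C; aqueous work-up
Reagents that add atoms: none
Why: Copper-catalysed Grignard opening of the glycidic ester at the CH2 remote from the ester, which is faster than carbonyl addition at low temperature; C2 is untouched and stays R.

**Step 9**
Reactants: 13 methyl (2R)-2-hydroxypent-4-enoate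
Product: 14 methyl (2R)-2-[(triethylsilyl)oxy]pent-4-enoate
Conditions: TESCl, imidazole, CH2Cl2, 0 °C → rt
Reagents that add atoms: triethylsilyl chloride (TESCl), CC[Si](Cl)(CC)CC
Why: Silylation gives an ether that survives Grignard chemistry, metathesis and hydrogenation and leaves with fluoride at the end.

**Step 10**
Reactants: 14 methyl (2R)-2-[(triethylsilyl)oxy]pent-4-enoate
Product: 15 (2R)-N-methoxy-N-methyl-2-[(triethylsilyl)oxy]pent-4-enamide
Conditions: MeNHOMe·HCl (1.5 equiv), iPrMgCl (3.0 equiv), THF, −20 → 0 °C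
Reagents that add atoms: N,O-dimethylhydroxylamine hydrochloride, CNOC.Cl
Why: Aminolysis of the ester by the chloromagnesium amide (Weinreb amide formation) under non-enolising, low-temperature conditions that keep the α-oxygenated centre R.

**Step 11**
Reactants: 15 (2R)-N-methoxy-N-methyl-2-[(triethylsilyl)oxy]pent-4-enamide; 16 pentylmagnesium bromide
Product: 18 (4R)-4-[(triethylsilyl)oxy]dec-1-en-5-one, via tetrahedral magnesium chelate 17 (not isolated)
Conditions: 16 (1.5 equiv), THF, −20 → 0 °C; cold aqueous work-up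
Reagents that add atoms: none
Why: Weinreb ketone synthesis, in which the chelated adduct 17 stops over-addition and releases the ketone only on work-up, without epimerising the α-silyloxy centre.

**Step 12**
Reactants: 11 (2R)-1-{3,5-bis[(triisopropylsilyl)oxy]phenyl}pent-4-en-2-yl acetate; 18 (4R)-4-[(triethylsilyl)oxy]dec-1-en-5-one
Product: 19 (2R,4E,7R)-1-{3,5-bis[(triisopropylsilyl)oxy]phenyl}-8-oxo-7-[(triethylsilyl)oxy]tridec-4-en-2-yl acetate
Conditions: 18 (2.5 equiv), second-generation Hoveyda–Grubbs catalyst RuCl2(=CH-C6H4-2-OiPr)(H2IMes) (5 mol%), 1,4-benzoquinone (10 mol%), CH2Cl2, 40 °C, argon sweep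
Reagents that add atoms: none
Why: Olefin cross-metathesis of two terminal alkenes driven by loss of ethylene, with the excess of 18 biasing the statistical mixture toward the cross product and neither stereocentre involved.

**Step 13**
Reactants: 19 (2R,4E,7R)-1-{3,5-bis[(triisopropylsilyl)oxy]phenyl}-8-oxo-7-[(triethylsilyl)oxy]tridec-4-en-2-yl acetate
Product: 20 (2R,7R)-1-{3,5-bis[(triisopropylsilyl)oxy]phenyl}-8-oxo-7-[(triethylsilyl)oxy]tridecan-2-yl acetate
Conditions: H2 (1 atm), 10% Pd/C, EtOAc, rt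
Reagents that add atoms: none
Why: Heterogeneous catalytic hydrogenation saturates the disubstituted alkene (both geometric isomers converge) and leaves the ketone, acetate and silyl ethers alone in EtOAc.

**Step 14**
Reactants: 20 (2R,7R)-1-{3,5-bis[(triisopropylsilyl)oxy]phenyl}-8-oxo-7-[(triethylsilyl)oxy]tridecan-2-yl acetate
Product: 21 (2R,7R)-1-(3,5-dihydroxyphenyl)-7-hydroxy-8-oxotridecan-2-yl acetate
Conditions: Bu4NF/AcOH (1:1, 6 equiv), THF, 0 °C → rt
Reagents that add atoms: none
Why: Fluoride-driven desilylation of the two aryl silyl ethers and the triethylsilyl ether, buffered with acetic acid so the acetate and the base-sensitive α-hydroxy ketone (and its stereocentre) survive.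

**Compound list**
1 | (R)-epichlorohydrin, (2R)-2-(chloromethyl)oxirane | ClC[C@H]1CO1 | starting material
2 | vinylmagnesium bromide | C=C[Mg]Br | starting material
3 | (2R)-1-chloropent-4-en-2-ol | ClC[C@H](O)CC=C | intermediate
4 | (2R)-2-(prop-2-en-1-yl)oxirane | C=CC[C@@H]1CO1 | intermediate
5 | resorcinol (benzene-1,3-diol) | Oc1cccc(O)c1 | starting material
6 | 1,3-bis[(triisopropylsilyl)oxy]benzene | CC(C)[Si](Oc1cccc(O[Si](C(C)C)(C(C)C)C(C)C)c1)(C(C)C)C(C)C | intermediate
7 | 2-{3,5-bis[(triisopropylsilyl)oxy]phenyl}-4,4,5,5-tetramethyl-1,3,2-dioxaborolane | CC(C)[Si](Oc1cc(O[Si](C(C)C)(C(C)C)C(C)C)cc(c1)B1OC(C)(C)C(C)(C)O1)(C(C)C)C(C)C | intermediate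
8 | 1-bromo-3,5-bis[(triisopropylsilyl)oxy]benzene | CC(C)[Si](Oc1cc(Br)cc(O[Si](C(C)C)(C(C)C)C(C)C)c1)(C(C)C)C(C)C | intermediate
9 | {3,5-bis[(triisopropylsilyl)oxy]phenyl}magnesium bromide | CC(C)[Si](Oc1cc([Mg]Br)cc(O[Si](C(C)C)(C(C)C)C(C)C)c1)(C(C)C)C(C)C | intermediate (not isolated)
10 | (2R)-1-{3,5-bis[(triisopropylsilyl)oxy]phenyl}pent-4-en-2-ol | C=CC[C@@H](O)Cc1cc(O[Si](C(C)C)(C(C)C)C(C)C)cc(O[Si](C(C)C)(C(C)C)C(C)C)c1 | intermediate
11 | (2R)-1-{3,5-bis[(triisopropylsilyl)oxy]phenyl}pent-4-en-2-yl acetate | C=CC[C@@H](OC(C)=O)Cc1cc(O[Si](C(C)C)(C(C)C)C(C)C)cc(O[Si](C(C)C)(C(C)C)C(C)C)c1 | intermediate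
12 | methyl (2R)-oxirane-2-carboxylate | COC(=O)[C@H]1CO1 | starting material
13 | methyl (2R)-2-hydroxypent-4-enoate | COC(=O)[C@H](O)CC=C | intermediate
14 | methyl (2R)-2-[(triethylsilyl)oxy]pent-4-enoate | COC(=O)[C@H](O[Si](CC)(CC)CC)CC=C | intermediate
15 | (2R)-N-methoxy-N-methyl-2-[(triethylsilyl)oxy]pent-4-enamide | CON(C)C(=O)[C@H](O[Si](CC)(CC)CC)CC=C | intermediate
16 | pentylmagnesium bromide | CCCCC[Mg]Br | starting material
17 | bromomagnesium alkoxide of (4R)-5-[methoxy(methyl)amino]-4-[(triethylsilyl)oxy]dec-1-en-5-ol (tetrahedral Weinreb adduct, C5 unspecified) | CCCCCC(O[Mg]Br)(N(C)OC)[C@H](O[Si](CC)(CC)CC)CC=C | intermediate (not isolated)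
18 | (4R)-4-[(triethylsilyl)oxy]dec-1-en-5-one | CCCCCC(=O)[C@H](O[Si](CC)(CC)CC)CC=C | intermediate
19 | (2R,4E,7R)-1-{3,5-bis[(triisopropylsilyl)oxy]phenyl}-8-oxo-7-[(triethylsilyl)oxy]tridec-4-en-2-yl acetate | CCCCCC(=O)[C@H](O[Si](CC)(CC)CC)C/C=C/C[C@@H](OC(C)=O)Cc1cc(O[Si](C(C)C)(C(C)C)C(C)C)cc(O[Si](C(C)C)(C(C)C)C(C)C)c1 | intermediate
20 | (2R,7R)-1-{3,5-bis[(triisopropylsilyl)oxy]phenyl}-8-oxo-7-[(triethylsilyl)oxy]tridecan-2-yl acetate | CCCCCC(=O)[C@H](O[Si](CC)(CC)CC)CCCC[C@@H](OC(C)=O)Cc1cc(O[Si](C(C)C)(C(C)C)C(C)C)cc(O[Si](C(C)C)(C(C)C)C(C)C)c1 | intermediate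
21 | (2R,7R)-1-(3,5-dihydroxyphenyl)-7-hydroxy-8-oxotridecan-2-yl acetate | CCCCCC(=O)[C@H](O)CCCC[C@H](Cc1cc(O)cc(O)c1)OC(C)=O | target

**Step count**
Total steps: 14. Longest linear sequence: 8 (steps 3, 4, 5, 6, 7, 12, 13, 14, from resorcinol 5). The other two chains are 7 steps each (steps 1, 2, 6, 7, 12–14 and steps 8–14).

**Steps most likely to fail, with fallbacks**

Step 5 (bromodeboronation). Hot aqueous methanol with CuBr2 and the HBr it releases may strip the aryl silyl ethers, and the lipophilic boronate dissolves poorly. The fallback sets out from 7 and comes back at 10, avoiding the halide and the Grignard altogether. Boronate 7 is allylated by Suzuki–Miyaura coupling (allyl bromide, Pd(PPh3)4 as the zerovalent palladium catalyst, CsF, THF, 65 °C) to 1-(prop-2-en-1-yl)-3,5-bis[(triisopropylsilyl)oxy]benzene F1. Lemieux–Johnson cleavage (OsO4 cat., NaIO4, 2,6-lutidine, dioxane/H2O) gives {3,5-bis[(triisopropylsilyl)oxy]phenyl}acetaldehyde F2, used crude. Brown allylation with B-allyldiisopinocampheylborane from the (−)-α-pinene series (made from (+)-Ipc2BOMe and allylmagnesium bromide; Et2O, −78 °C; then NaOH/H2O2) delivers allyl to the Re face and gives the R carbinol 10 under reagent control. Steps 1, 2 and 6 then fall away.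

Step 8 (glycidic ester opening). The Grignard can add to the ester carbonyl or give bromohydrin instead of opening the epoxide. The fallback sets out from 12 and comes back at 13, changing the electrophile to the carboxylate, which cannot suffer carbonyl addition. Ester 12 is saponified (KOH, EtOH, 0 °C) to potassium (2R)-oxirane-2-carboxylate F3. This is opened at its CH2 with excess 2 and CuI (cat.) in THF at −30 °C to (2R)-2-hydroxypent-4-enoic acid F4. Methylation of the carboxylate (MeI, KHCO3, DMF) returns 13 with the R centre untouched.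

Step 12 (cross-metathesis). Two precious olefins of similar reactivity give a statistical mixture, and the ketone or acetate oxygen may chelate and slow the ruthenium alkylidene. The fallback sets out from 15 (with 4 as partner) and comes back at 20. The metathesis is moved to cheap partners and the two halves are joined by epoxide opening instead.
- Amide 15 undergoes cross-metathesis with a fivefold excess of volatile 4 (same catalyst) to (2R,4E)-N-methoxy-N-methyl-6-[(2R)-oxiran-2-yl]-2-[(triethylsilyl)oxy]hex-4-enamide F5.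
- H2 over Pd/C in EtOAc gives (2R)-N-methoxy-N-methyl-6-[(2R)-oxiran-2-yl]-2-[(triethylsilyl)oxy]hexanamide F6.
- Grignard 9 (from 8 as in step 6; CuI cat., THF, −40 °C) opens the oxirane at its CH2 to (2R,7R)-8-{3,5-bis[(triisopropylsilyl)oxy]phenyl}-7-hydroxy-N-methoxy-N-methyl-2-[(triethylsilyl)oxy]octanamide F7. This relies on epoxide opening being faster than attack on the Weinreb amide at −40 °C, which is the weak point of the fallback.
- Reagent 16 (3 equiv, THF, 0 °C) turns the amide into the ketone (2R,7R)-1-{3,5-bis[(triisopropylsilyl)oxy]phenyl}-2-hydroxy-7-[(triethylsilyl)oxy]tridecan-8-one F8.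
- Acetylation as in step 7 gives 20.

**Further compounds**
F1 | step 5 | 1-(prop-2-en-1-yl)-3,5-bis[(triisopropylsilyl)oxy]benzene | C=CCc1cc(O[Si](C(C)C)(C(C)C)C(C)C)cc(O[Si](C(C)C)(C(C)C)C(C)C)c1
F2 | step 5 | {3,5-bis[(triisopropylsilyl)oxy]phenyl}acetaldehyde | O=CCc1cc(O[Si](C(C)C)(C(C)C)C(C)C)cc(O[Si](C(C)C)(C(C)C)C(C)C)c1
F3 | step 8 | potassium (2R)-oxirane-2-carboxylate | [K+].[O-]C(=O)[C@H]1CO1
F4 | step 8 | (2R)-2-hydroxypent-4-enoic acid | OC(=O)[C@H](O)CC=C
F5 | step 12 | (2R,4E)-N-methoxy-N-methyl-6-[(2R)-oxiran-2-yl]-2-[(triethylsilyl)oxy]hex-4-enamide | CON(C)C(=O)[C@H](O[Si](CC)(CC)CC)C/C=C/C[C@@H]1CO1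
F6 | step 12 | (2R)-N-methoxy-N-methyl-6-[(2R)-oxiran-2-yl]-2-[(triethylsilyl)oxy]hexanamide | CON(C)C(=O)[C@H](O[Si](CC)(CC)CC)CCCC[C@@H]1CO1
F7 | step 12 | (2R,7R)-8-{3,5-bis[(triisopropylsilyl)oxy]phenyl}-7-hydroxy-N-methoxy-N-methyl-2-[(triethylsilyl)oxy]octanamide | CON(C)C(=O)[C@H](O[Si](CC)(CC)CC)CCCC[C@@H](O)Cc1cc(O[Si](C(C)C)(C(C)C)C(C)C)cc(O[Si](C(C)C)(C(C)C)C(C)C)c1
F8 | step 12 | (2R,7R)-1-{3,5-bis[(triisopropylsilyl)oxy]phenyl}-2-hydroxy-7-[(triethylsilyl)oxy]tridecan-8-one | CCCCCC(=O)[C@H](O[Si](CC)(CC)CC)CCCC[C@@H](O)Cc1cc(O[Si](C(C)C)(C(C)C)C(C)C)cc(O[Si](C(C)C)(C(C)C)C(C)C)c1
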